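**Retrosynthetic overview**
1. Target 8 comes from the racemic trans alcohol 7 by lipase kinetic resolution; the relative configuration is already fixed at that point.
2. 7 comes from dialdehyde 6 by reducing only the saturated 2-formyl group and keeping the enal.
3. 6 comes from two molecules of 5-hydroxyconiferaldehyde 4: oxidative 8–O–4 phenoxyl coupling, then the 5-OH adds to quinone methide 5 and closes the dioxane (trans).
4. 4 comes from 5-hydroxyvanillin 1 and phosphonium salt 2 by a two-carbon Wittig homologation.
5. Ring order: both benzene rings come from 1; the 1,4-dioxane is the only ring made (step 2).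

Numbering used for the monomer: side-chain carbons C7, C8, C9 counted from the ring; O4 is the phenol oxygen para to the side chain and O5 is its neighbour.

Assumption: Candida antarctica lipase B acetylates the (2S,3S) enantiomer of 7 faster, the sense it shows with closely related trans-3-aryl-2-hydroxymethyl-1,4-benzodioxanes, so the target is the unreacted alcohol.

**Step 1**
Reactants: 1 3,4-dihydroxy-5-methoxybenzaldehyde (5-hydroxyvanillin); 2 (1,3-dioxolan-2-ylmethyl)triphenylphosphonium bromide
Product: 4 (E)-3-(3,4-dihydroxy-5-methoxyphenyl)prop-2-enal (5-hydroxyconiferaldehyde), via vinyl dioxolane 3 (not isolated)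
Conditions: 2 (1.5 equiv), KOtBu (3.6 equiv), THF, 0 to 50 °C, Ar; then 1 M HCl/THF, rt
Reagents that add atoms: water, O
Why: Wittig olefination with a masked-formyl, non-stabilised ylide (the extra base carries the catechol as its dianion, and vinyl dioxolane 3 cannot be homologated a second time), then acid hydrolysis of the acetal, during which the E/Z mixture converges on the conjugated (E)-enal; no stereocentre is formed.

**Step 2**
Reactants: 4 (E)-3-(3,4-dihydroxy-5-methoxyphenyl)prop-2-enal (two molecules)
Product: 7 racemic (E)-3-[(2R,3R)-3-(3,4-dihydroxy-5-methoxyphenyl)-2-(hydroxymethyl)-8-methoxy-2,3-dihydro-1,4-benzodioxin-6-yl]prop-2-enal (trans racemate), via quinone methide 5 (not isolated), via dialdehyde 6 (not isolated)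
Conditions: Ag2CO3 (0.6 equiv), acetone/toluene 1:2, rt, dark, Ar; filter through Celite, evaporate below 25 °C; then NaBH4 (0.5 equiv), EtOH/CH2Cl2 3:7, −78 °C; aq. NH4Cl
Reagents that add atoms: none
Why: Oxidative phenol coupling of the lignan-forming type (silver-mediated, as in the dimerisation of caffeate esters to 1,4-benzodioxane neolignans), in which the phenoxyl radical of 4 carries spin on O4 and on C8, so C8 of one unit bonds to O4 of the other and the neighbouring 5-OH adds to C7 of quinone methide 5, closing the dioxane with aryl and formyl trans (reinforced by the epimerisable formyl-bearing centre settling diequatorial) as a racemate, after which NaBH4 at −78 °C reduces only the activated saturated α-aryloxy aldehyde and not the aryl-conjugated enal (chemoselective borohydride reduction).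

**Step 3**
Reactants: 7 racemic (E)-3-[(2R,3R)-3-(3,4-dihydroxy-5-methoxyphenyl)-2-(hydroxymethyl)-8-methoxy-2,3-dihydro-1,4-benzodioxin-6-yl]prop-2-enal
Product: 8 (E)-3-[(2R,3R)-3-(3,4-dihydroxy-5-methoxyphenyl)-2-(hydroxymethyl)-8-methoxy-2,3-dihydro-1,4-benzodioxin-6-yl]prop-2-enal (CNP0103768.1)
Conditions: Novozym 435 (immobilised Candida antarctica lipase B), vinyl acetate (5 equiv), acetone/t-BuOMe 1:4, 40 °C, to about 55% conversion; silica gel chromatography
Reagents that add atoms: none
Why: Lipase-catalysed kinetic resolution by transesterification, in which the enzyme acetylates only the primary alcohol (not the phenols) and does so faster for the (2S,3S) enantiomer, so that past 50% conversion the unreacted (2R,3R) alcohol 8 is left in high ee and is separated from the acetate; the trans relationship set in step 2 is untouched.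

**Compound list**
1 | 3,4-dihydroxy-5-methoxybenzaldehyde (5-hydroxyvanillin) | COc1cc(C=O)cc(O)c1O | starting material
2 | (1,3-dioxolan-2-ylmethyl)triphenylphosphonium bromide | [Br-].C(C1OCCO1)[P+](c2ccccc2)(c3ccccc3)c4ccccc4 | starting material
3 | 5-[2-(1,3-dioxolan-2-yl)ethenyl]-3-methoxybenzene-1,2-diol (E/Z mixture, geometry not defined) | COc1cc(C=CC2OCCO2)cc(O)c1O | intermediate
4 | (E)-3-(3,4-dihydroxy-5-methoxyphenyl)prop-2-enal (5-hydroxyconiferaldehyde) | COc1cc(/C=C/C=O)cc(O)c1O | intermediate
5 | (E)-3-[3-hydroxy-5-methoxy-4-({1-oxo-3-[3-hydroxy-5-methoxy-4-oxocyclohexa-2,5-dien-1-ylidene]propan-2-yl}oxy)phenyl]prop-2-enal (p-quinone methide, racemic at C8) | COC1=CC(=CC(C=O)Oc2c(O)cc(/C=C/C=O)cc2OC)C=C(O)C1=O | intermediate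
6 | racemic trans (2S,3R)-3-(3,4-dihydroxy-5-methoxyphenyl)-8-methoxy-6-[(E)-3-oxoprop-1-enyl]-2,3-dihydro-1,4-benzodioxine-2-carbaldehyde (both enantiomers written) | COc1cc([C@H]2Oc3cc(/C=C/C=O)cc(OC)c3O[C@@H]2C=O)cc(O)c1O.COc1cc([C@@H]2Oc3cc(/C=C/C=O)cc(OC)c3O[C@H]2C=O)cc(O)c1O | intermediate
7 | racemic trans (E)-3-[(2R,3R)-3-(3,4-dihydroxy-5-methoxyphenyl)-2-(hydroxymethyl)-8-methoxy-2,3-dihydro-1,4-benzodioxin-6-yl]prop-2-enal (both enantiomers written) | COc1cc([C@H]2Oc3cc(/C=C/C=O)cc(OC)c3O[C@@H]2CO)cc(O)c1O.COc1cc([C@@H]2Oc3cc(/C=C/C=O)cc(OC)c3O[C@H]2CO)cc(O)c1O | intermediate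
8 | (E)-3-[(2R,3R)-3-(3,4-dihydroxy-5-methoxyphenyl)-2-(hydroxymethyl)-8-methoxy-2,3-dihydro-1,4-benzodioxin-6-yl]prop-2-enal | COc1cc([C@H]2Oc3cc(/C=C/C=O)cc(OC)c3O[C@@H]2CO)cc(O)c1O | target

**Step count**
Total: 3 steps. Step 2 runs the coupling and the reduction back to back on the unpurified dialdehyde 6.
Longest linear sequence: 3 steps (1 → 4 → 7 → 8).

**Steps most likely to fail, with fallbacks**

Step 2 is the riskiest. The dimerisation of the aldehyde monomer may give 8–8 or 8–O–5 dimers, dialdehyde 6 may ring-open by β-elimination to the enol ether, or the product catechol may be oxidised further. The fallback sets out from 4 and puts C9 at the alcohol level before coupling. One portion of 4 is reduced with NaBH4 in EtOAc at rt (1,2-reduction) to 5-[(E)-3-hydroxyprop-1-enyl]-3-methoxybenzene-1,2-diol F1 (5-hydroxyconiferyl alcohol). F1 is then added slowly to excess 4 (3 equiv) and Ag2CO3 in acetone/toluene. The cross 8–O–4 coupling passes through (E)-3-[3-hydroxy-4-({1-hydroxy-3-[3-hydroxy-5-methoxy-4-oxocyclohexa-2,5-dien-1-ylidene]propan-2-yl}oxy)-5-methoxyphenyl]prop-2-enal F2, the quinone methide, which closes to the trans racemate directly. Neither the labile dialdehyde nor the selective reduction is needed, and the route is rejoined at 7.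

Step 3 comes next. The enzyme may discriminate poorly, or in the opposite sense, on this substrate. The fallback sets out from 7 and resolves it physically by preparative supercritical-fluid chromatography on an amylose tris(3,5-dimethylphenylcarbamate) phase. This works whatever the enzyme preference, makes no new compound (F0), and comes back at 8.

Step 1 is third. The Wittig reaction on the electron-rich, air-sensitive catecholate dianion may be sluggish. The fallback sets out from 1 and works under neutral conditions on a protected substrate. Ac2O/pyridine gives 3,4-diacetoxy-5-methoxybenzaldehyde F3. The stabilised ylide (triphenylphosphoranylidene)acetaldehyde in toluene at 80 °C converts it into (E)-3-(3,4-diacetoxy-5-methoxyphenyl)prop-2-enal F4. K2CO3/MeOH at 0 °C removes both acetates, and the route is rejoined at 4.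

**Further compounds**
F1 | step 2 | 5-[(E)-3-hydroxyprop-1-enyl]-3-methoxybenzene-1,2-diol | COc1cc(/C=C/CO)cc(O)c1O
F2 | step 2 | (E)-3-[3-hydroxy-4-({1-hydroxy-3-[3-hydroxy-5-methoxy-4-oxocyclohexa-2,5-dien-1-ylidene]propan-2-yl}oxy)-5-methoxyphenyl]prop-2-enal | COC1=CC(=CC(CO)Oc2c(O)cc(/C=C/C=O)cc2OC)C=C(O)C1=O
F0 | step 3 | none | none
F3 | step 1 | 3,4-diacetoxy-5-methoxybenzaldehyde | COc1cc(C=O)cc(OC(C)=O)c1OC(C)=O
F4 | step 1 | (E)-3-(3,4-diacetoxy-5-methoxyphenyl)prop-2-enal | COc1cc(/C=C/C=O)cc(OC(C)=O)c1OC(C)=O
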